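Heteroartonin A: proposed total synthesis by Diels–Alder benzannulation of ring B

**Plan**
- **Cuts:** Ring C is opened first at O1–C8a (aryl fluoride displacement) and at C3–C4 (enolate acylation). This separates ring A as 2,4,6-trifluorobenzoyl chloride from a ring B aryl ketone whose chain already holds C2, C3 and the 3-prenyl group. Ring B is then cut at C5'–C6' and C1'–C2'.
- **Enabling feature:** Ring B has oxygen on C2', C4' and C5', carbon on C1' and C3', and hydrogen only on C6'. This is the pattern of a 1,1,3,4-tetraoxygenated 2-prenylbuta-1,3-diene (C2'–C5') joined to the two alkyne carbons of a terminal ynone (C1', C6').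
- **Forward order:** The diene (steps 1–5) and the ynone (steps 6–8) are made separately. Ring B arises first (step 9), ring A is attached by C-acylation (step 11), and ring C closes last (step 12). The two remaining fluorines then become hydroxyls (steps 13–14) and the acetals are removed (step 15).
- **Stereochemistry:** The target has no stereocentre and no E/Z-isomeric alkene. The only geometry that matters is the outward C5' alkoxy group of the diene, set when the dienolate is silylated. The sp3 centres of the cycloadduct vanish on aromatisation.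

Key step: step 9

Assumption: the enol ether ester and the ketene acetal end of the diene are drawn as the expected major geometric isomers. Both isomers of the ester give the same dienolate, and the ketene acetal geometry is lost on aromatisation.

Step 1
Reactants: 1 methyl glycolate
Product: 2 methyl 2-(methoxymethoxy)acetate
Conditions: MOMCl, i-Pr2NEt, CH2Cl2, 0 → 23 °C
Reagents that add atoms: chloromethyl methyl ether (MOMCl), COCCl
Why: Williamson-type O-alkylation of the primary alcohol by the reactive α-chloro ether under a hindered amine base forms the acetal and leaves the ester untouched.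

Step 2
Reactants: 2 methyl 2-(methoxymethoxy)acetate, 3 methyl acetate
Product: 4 methyl 4-(methoxymethoxy)-3-oxobutanoate
Conditions: 3 (3 equiv), LiN(i-Pr)2 (3.2 equiv), THF, −78 °C; then 2, −78 → −30 °C; aq NH4Cl
Reagents that add atoms: none
Why: Crossed Claisen condensation, in which the preformed lithium enolate of methyl acetate, used in excess, adds to the inductively activated α-alkoxy ester and deprotonation of the β-keto ester formed prevents a second addition.

Step 3
Reactants: 4 methyl 4-(methoxymethoxy)-3-oxobutanoate, 5 prenyl bromide (1-bromo-3-methylbut-2-ene)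
Product: 6 methyl 2-[2-(methoxymethoxy)acetyl]-5-methylhex-4-enoate (racemic, labile centre)
Conditions: K2CO3, acetone, 23 → 45 °C
Reagents that add atoms: none
Why: SN2 C-alkylation of the stabilised β-keto ester enolate by an allylic bromide occurs at the doubly activated carbon, and the mild carbonate base with one equivalent of bromide limits dialkylation.

Step 4
Reactants: 6 methyl 2-[2-(methoxymethoxy)acetyl]-5-methylhex-4-enoate
Product: 7 methyl (2E)-3-methoxy-4-(methoxymethoxy)-2-(3-methylbut-2-enyl)but-2-enoate
Conditions: NaH, THF–DMPU, 0 °C; Me2SO4, 0 → 23 °C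
Reagents that add atoms: dimethyl sulfate, COS(=O)(=O)OC
Why: O-alkylation of an ambident enolate is favoured by a dissociated sodium enolate in a dipolar aprotic medium and by a hard sulfate electrophile, and C-methylation is further disfavoured because it would have to build a quaternary carbon.

Step 5
Reactants: 7 methyl (2E)-3-methoxy-4-(methoxymethoxy)-2-(3-methylbut-2-enyl)but-2-enoate
Product: 8 (1Z,3Z)-1,3-dimethoxy-4-(methoxymethoxy)-2-(3-methylbut-2-enyl)-1-(trimethylsilyloxy)buta-1,3-diene
Conditions: LiN(i-Pr)2, THF, −78 °C; Me3SiCl, −78 → 0 °C; pentane, filtration under argon, used crude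
Reagents that add atoms: chlorotrimethylsilane, C[Si](C)(C)Cl
Why: Kinetic γ-deprotonation of the β-alkoxy enoate gives the extended dienolate, which the hard silyl chloride traps on the ester oxygen (vinylogous silyl ketene acetal formation), while allylic strain against the fully substituted neighbouring carbon turns the OMOM group outward.

Step 6
Reactants: 9 2-methylbut-3-en-2-ol, 10 ethyl vinyl ether
Product: 12 5-methylhex-4-enal, via allyl vinyl ether 11 (not isolated)
Conditions: 10 (excess), H3PO4 (cat.), sealed vessel, 150 °C
Reagents that add atoms: none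
Why: Acid-catalysed vinyl ether exchange followed by an aliphatic Claisen [3,3] rearrangement (Saucy–Marbet type) of the tertiary allyl vinyl ether forms the C–C bond and moves the alkene into the trisubstituted position.

Step 7
Reactants: 12 5-methylhex-4-enal, 13 ethynylmagnesium bromide
Product: 14 7-methyloct-6-en-1-yn-3-ol (racemic)
Conditions: THF, 0 °C; aq NH4Cl
Reagents that add atoms: none
Why: 1,2-Addition of an alkynyl Grignard reagent to an unhindered aldehyde; the carbinol centre is formed racemic and is erased in the next step.

Step 8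
Reactants: 14 7-methyloct-6-en-1-yn-3-ol
Product: 15 7-methyloct-6-en-1-yn-3-one
Conditions: MnO2 (activated, excess), CH2Cl2, 23 °C
Reagents that add atoms: none
Why: Heterogeneous MnO2 oxidation is selective for activated (here propargylic) alcohols and touches neither the isolated alkene nor the terminal alkyne.

Step 9
Reactants: 8 (1Z,3Z)-1,3-dimethoxy-4-(methoxymethoxy)-2-(3-methylbut-2-enyl)-1-(trimethylsilyloxy)buta-1,3-diene, 15 7-methyloct-6-en-1-yn-3-one
Product: 18 1-[2-hydroxy-4-methoxy-5-(methoxymethoxy)-3-(3-methylbut-2-enyl)phenyl]-5-methylhex-4-en-1-one, via cycloadduct 16 (not isolated), via dienone 17 (not isolated)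
Conditions: 8 (1.5 equiv), toluene, argon, 23 → 80 °C; then SiO2, CH2Cl2, 23 °C
Reagents that add atoms: none
Why: The two ketene acetal oxygens on C2' and the methoxy group on C4' make C5' the nucleophilic diene terminus, which attacks the unsubstituted β-alkyne carbon of 15 (C6') while the developing allenolate carbon C1' closes onto the oxocarbenium-like C2', i.e. a thermal, strongly asynchronous normal-electron-demand Diels–Alder reaction forming C5'–C6' and C1'–C2'. The closest known reaction type is the cycloaddition–aromatisation of 1,1,3-trioxygenated silyl ketene acetal dienes with propiolates and alkynyl ketones to give salicylate- and resorcylate-type arenes. Ring B closes as a six-membered carbocycle in the intermolecular [4+2] mode, four carbons coming from 8 and two from 15. Cycloadduct 16 carries a mixed methyl silyl ketal at C2' that expels methoxytrimethylsilane to give dienone 17, and enolisation of its C5'–H delivers the phenol without any oxidant, so the two sp3 centres of 16 are erased and no stereocentre has to be controlled. The selectivity needed is regiochemical and is secured by matched polarisation, three donor oxygens pushing towards C5' against only O5' pushing towards C2' while the ketone makes the terminal alkyne carbon the electrophilic one, and the outward OMOM group lets the 2,3-disubstituted diene reach its s-cis form. Because only O2' is unmasked in the product, and is tied up in a hydrogen bond to the ketone, it can be handled separately from the still acetal-protected O5'.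

Step 10
Reactants: 18 1-[2-hydroxy-4-methoxy-5-(methoxymethoxy)-3-(3-methylbut-2-enyl)phenyl]-5-methylhex-4-en-1-one
Product: 19 1-[4-methoxy-2,5-bis(methoxymethoxy)-3-(3-methylbut-2-enyl)phenyl]-5-methylhex-4-en-1-one
Conditions: NaH (1.1 equiv), MOMCl, DMF, 0 → 23 °C
Reagents that add atoms: chloromethyl methyl ether (MOMCl), COCCl
Why: Williamson-type alkylation of the sodium phenoxide, whose formation breaks the hydrogen bond to the ketone, succeeds at this flanked position because the electrophile is small and very reactive, and the far less acidic ketone α-protons are not touched by one equivalent of base.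

Step 11
Reactants: 19 1-[4-methoxy-2,5-bis(methoxymethoxy)-3-(3-methylbut-2-enyl)phenyl]-5-methylhex-4-en-1-one, 20 2,4,6-trifluorobenzoyl chloride
Product: 21 1-[4-methoxy-2,5-bis(methoxymethoxy)-3-(3-methylbut-2-enyl)phenyl]-2-(3-methylbut-2-enyl)-3-(2,4,6-trifluorophenyl)propane-1,3-dione (racemic, labile centre)
Conditions: LiN(SiMe3)2 (2.2 equiv), THF, −78 °C; 20, −78 → 0 °C; aq NH4Cl
Reagents that add atoms: none
Why: Claisen-type C-acylation of the tightly ion-paired lithium enolate by an aroyl chloride forms C3–C4, and the second equivalent of the hindered amide takes up the acidic 1,3-diketone so that it cannot quench unreacted enolate.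

Step 12
Reactants: 21 1-[4-methoxy-2,5-bis(methoxymethoxy)-3-(3-methylbut-2-enyl)phenyl]-2-(3-methylbut-2-enyl)-3-(2,4,6-trifluorophenyl)propane-1,3-dione
Product: 22 5,7-difluoro-2-[4-methoxy-2,5-bis(methoxymethoxy)-3-(3-methylbut-2-enyl)phenyl]-3-(3-methylbut-2-enyl)chromen-4-one
Conditions: K2CO3, DMF, 23 → 60 °C
Reagents that add atoms: none
Why: Intramolecular SNAr, in which the enolate oxygen on C2 displaces an ortho fluoride activated by the adjacent carbonyl and two further fluorines, closes the six-membered ring C, and since both ortho fluorines are equivalent and the other enolate oxygen could only form a four-membered ring, a single chromone should result.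

Step 13
Reactants: 22 5,7-difluoro-2-[4-methoxy-2,5-bis(methoxymethoxy)-3-(3-methylbut-2-enyl)phenyl]-3-(3-methylbut-2-enyl)chromen-4-one
Product: 23 2-[4-methoxy-2,5-bis(methoxymethoxy)-3-(3-methylbut-2-enyl)phenyl]-3-(3-methylbut-2-enyl)-5,7-bis[2-(trimethylsilyl)ethoxy]chromen-4-one
Conditions: Me3SiCH2CH2OH (6 equiv), NaH (5 equiv), DMF, 0 → 60 °C
Reagents that add atoms: 2-(trimethylsilyl)ethanol, C[Si](C)(C)CCO
Why: Twofold SNAr (addition–elimination) is possible because C5–F and C7–F lie ortho and para to the C4 carbonyl, which stabilises both Meisenheimer intermediates, and because the two sites are meta to each other the first alkoxy group weakens the second substitution only indirectly.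

Step 14
Reactants: 23 2-[4-methoxy-2,5-bis(methoxymethoxy)-3-(3-methylbut-2-enyl)phenyl]-3-(3-methylbut-2-enyl)-5,7-bis[2-(trimethylsilyl)ethoxy]chromen-4-one
Product: 24 5,7-dihydroxy-2-[4-methoxy-2,5-bis(methoxymethoxy)-3-(3-methylbut-2-enyl)phenyl]-3-(3-methylbut-2-enyl)chromen-4-one
Conditions: n-Bu4NF (5 equiv), THF, 23 → 50 °C; aq NH4Cl
Reagents that add atoms: none
Why: Fluoride attack on silicon triggers β-fragmentation to ethylene and the carbonyl-stabilised 5- and 7-phenoxides (the standard cleavage of 2-silylethyl aryl ethers), MOM acetals and prenyl groups being inert, and running this basic step first keeps the oxidation-prone ring B hydroquinone masked.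

Step 15
Reactants: 24 5,7-dihydroxy-2-[4-methoxy-2,5-bis(methoxymethoxy)-3-(3-methylbut-2-enyl)phenyl]-3-(3-methylbut-2-enyl)chromen-4-one
Product: 25 heteroartonin A, 2-[2,5-dihydroxy-4-methoxy-3-(3-methylbut-2-enyl)phenyl]-5,7-dihydroxy-3-(3-methylbut-2-enyl)chromen-4-one
Conditions: HCl (cat.), MeOH, argon, 40 °C
Reagents that add atoms: none
Why: Acid-catalysed transacetalisation of the two aryl MOM ethers to methanol is faster than protonation of the trisubstituted alkenes at low acid concentration and mild temperature, so the prenyl groups should escape chroman formation, and the hydroquinone is set free only in an acidic, oxygen-free medium.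

**Compound list**
1 | methyl glycolate | COC(=O)CO | starting material
2 | methyl 2-(methoxymethoxy)acetate | COCOCC(=O)OC | intermediate
3 | methyl acetate | CC(=O)OC | starting material
4 | methyl 4-(methoxymethoxy)-3-oxobutanoate | COCOCC(=O)CC(=O)OC | intermediate
5 | prenyl bromide (1-bromo-3-methylbut-2-ene) | CC(C)=CCBr | starting material
6 | methyl 2-[2-(methoxymethoxy)acetyl]-5-methylhex-4-enoate (racemic) | COCOCC(=O)C(CC=C(C)C)C(=O)OC | intermediate
7 | methyl (2E)-3-methoxy-4-(methoxymethoxy)-2-(3-methylbut-2-enyl)but-2-enoate | COCOC/C(OC)=C(/CC=C(C)C)C(=O)OC | intermediate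
8 | (1Z,3Z)-1,3-dimethoxy-4-(methoxymethoxy)-2-(3-methylbut-2-enyl)-1-(trimethylsilyloxy)buta-1,3-diene | COCO/C=C(OC)/C(CC=C(C)C)=C(/OC)O[Si](C)(C)C | intermediate
9 | 2-methylbut-3-en-2-ol | C=CC(C)(C)O | starting material
10 | ethyl vinyl ether | C=COCC | starting material
11 | 3-(ethenyloxy)-3-methylbut-1-ene (not isolated) | C=COC(C)(C)C=C | intermediate
12 | 5-methylhex-4-enal | CC(C)=CCCC=O | intermediate
13 | ethynylmagnesium bromide | C#C[Mg]Br | starting material
14 | 7-methyloct-6-en-1-yn-3-ol (racemic) | C#CC(O)CCC=C(C)C | intermediate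
15 | 7-methyloct-6-en-1-yn-3-one | C#CC(=O)CCC=C(C)C | intermediate
16 | 1-[4,6-dimethoxy-3-(methoxymethoxy)-5-(3-methylbut-2-enyl)-6-(trimethylsilyloxy)cyclohexa-1,4-dien-1-yl]-5-methylhex-4-en-1-one (racemic, 6-OMe cis to 3-OMOM as follows from suprafacial addition; not isolated) | COCO[C@H]1C=C(C(=O)CCC=C(C)C)[C@](OC)(O[Si](C)(C)C)C(CC=C(C)C)=C1OC | intermediate
17 | 3-methoxy-4-(methoxymethoxy)-6-(5-methylhex-4-enoyl)-2-(3-methylbut-2-enyl)cyclohexa-2,5-dien-1-one (racemic; not isolated) | COCOC1C=C(C(=O)CCC=C(C)C)C(=O)C(CC=C(C)C)=C1OC | intermediate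
18 | 1-[2-hydroxy-4-methoxy-5-(methoxymethoxy)-3-(3-methylbut-2-enyl)phenyl]-5-methylhex-4-en-1-one | COCOc1cc(C(=O)CCC=C(C)C)c(O)c(CC=C(C)C)c1OC | intermediate
19 | 1-[4-methoxy-2,5-bis(methoxymethoxy)-3-(3-methylbut-2-enyl)phenyl]-5-methylhex-4-en-1-one | COCOc1cc(C(=O)CCC=C(C)C)c(OCOC)c(CC=C(C)C)c1OC | intermediate
20 | 2,4,6-trifluorobenzoyl chloride | O=C(Cl)c1c(F)cc(F)cc1F | starting material
21 | 1-[4-methoxy-2,5-bis(methoxymethoxy)-3-(3-methylbut-2-enyl)phenyl]-2-(3-methylbut-2-enyl)-3-(2,4,6-trifluorophenyl)propane-1,3-dione (racemic) | COCOc1cc(C(=O)C(CC=C(C)C)C(=O)c2c(F)cc(F)cc2F)c(OCOC)c(CC=C(C)C)c1OC | intermediate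
22 | 5,7-difluoro-2-[4-methoxy-2,5-bis(methoxymethoxy)-3-(3-methylbut-2-enyl)phenyl]-3-(3-methylbut-2-enyl)chromen-4-one | COCOc1cc(-c2oc3cc(F)cc(F)c3c(=O)c2CC=C(C)C)c(OCOC)c(CC=C(C)C)c1OC | intermediate
23 | 2-[4-methoxy-2,5-bis(methoxymethoxy)-3-(3-methylbut-2-enyl)phenyl]-3-(3-methylbut-2-enyl)-5,7-bis[2-(trimethylsilyl)ethoxy]chromen-4-one | COCOc1cc(-c2oc3cc(OCC[Si](C)(C)C)cc(OCC[Si](C)(C)C)c3c(=O)c2CC=C(C)C)c(OCOC)c(CC=C(C)C)c1OC | intermediate
24 | 5,7-dihydroxy-2-[4-methoxy-2,5-bis(methoxymethoxy)-3-(3-methylbut-2-enyl)phenyl]-3-(3-methylbut-2-enyl)chromen-4-one | COCOc1cc(-c2oc3cc(O)cc(O)c3c(=O)c2CC=C(C)C)c(OCOC)c(CC=C(C)C)c1OC | intermediate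
25 | heteroartonin A | COc1c(O)cc(-c2oc3cc(O)cc(O)c3c(=O)c2CC=C(C)C)c(O)c1CC=C(C)C | target

**Step count**
Total step count: 15. Longest linear sequence: 12 (steps 1–5 and 9–15). The ynone arm (steps 6–8) is convergent.

**Steps most likely to fail**

**Step 9.**
- **Risk:** The crowded, fully oxygenated diene may cycloadd slowly. Protodesilylation of the ketene acetal, proton or silyl transfer involving the enolisable ynone, oligomerisation of the terminal ynone, or conjugate addition without ring closure could then take over.
- **Fallback:** The route sets out from 8 and keeps the same ring B disconnection, but uses a non-enolisable, thermally robust dienophile and attaches the ketone chain afterwards.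
- Heating 8 with methyl propiolate in toluene at 110 °C, then silica gel, should give methyl 2-hydroxy-4-methoxy-5-(methoxymethoxy)-3-(3-methylbut-2-enyl)benzoate F1.
- NaH and MOMCl in DMF should convert it into methyl 4-methoxy-2,5-bis(methoxymethoxy)-3-(3-methylbut-2-enyl)benzoate F2.
- MeNH(OMe)·HCl with i-PrMgCl in THF should give N,4-dimethoxy-2,5-bis(methoxymethoxy)-N-methyl-3-(3-methylbut-2-enyl)benzamide F3.
- Commercial 5-bromo-2-methylpent-2-ene and Mg in THF give (4-methylpent-3-enyl)magnesium bromide F4, which adds once to F3.
- The fallback comes back to the route at 19.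

**Step 4.**
- **Risk:** Methylation through carbon, giving a quaternary α-methyl β-keto ester, may compete with the desired attack through oxygen.
- **Fallback:** The route sets out from 6, avoids enolate methylation altogether, and places the methyl group on a phenol after the benzannulation.
- Me3SiCl and Et3N should give methyl (2Z)-4-(methoxymethoxy)-2-(3-methylbut-2-enyl)-3-(trimethylsilyloxy)but-2-enoate F5.
- LiN(i-Pr)2 then Me3SiCl at −78 °C should give (1Z,3Z)-1-methoxy-4-(methoxymethoxy)-2-(3-methylbut-2-enyl)-1,3-bis(trimethylsilyloxy)buta-1,3-diene F6.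
- Cycloaddition of F6 with 15 under the conditions of step 9 should give 1-[2,4-dihydroxy-5-(methoxymethoxy)-3-(3-methylbut-2-enyl)phenyl]-5-methylhex-4-en-1-one F7.
- In F7 the 2'-hydroxyl is hydrogen-bonded to the ketone and unreactive, so one equivalent of MeI with K2CO3 in acetone should methylate only the 4'-hydroxyl.
- The fallback comes back to the route at 18.

**Step 13.**
- **Risk:** The exchange may stall after the first fluoride, because the new alkoxy group weakens the activation by the carbonyl. At the higher temperature then needed, the β-silyl alkoxide may fragment in a Peterson-type manner to a silanolate, whose addition would leave a deactivating phenoxide.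
- **Fallback:** The route sets out from 22 and uses a silicon-free hydroxide surrogate that tolerates forcing conditions and is removed by metal catalysis.
- Allyl alcohol and NaH in DMF at 80–90 °C should give 2-[4-methoxy-2,5-bis(methoxymethoxy)-3-(3-methylbut-2-enyl)phenyl]-3-(3-methylbut-2-enyl)-5,7-bis(prop-2-enyloxy)chromen-4-one F8.
- The zerovalent palladium complex Pd(PPh3)4 (cat.) with morpholine in THF at 23 °C should cleave both allyl aryl ethers through π-allyl intermediates without touching the C-prenyl groups or the acetals.
- The fallback comes back to the route at 24.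

Further compounds
F1 | step 9 | methyl 2-hydroxy-4-methoxy-5-(methoxymethoxy)-3-(3-methylbut-2-enyl)benzoate | COCOc1cc(C(=O)OC)c(O)c(CC=C(C)C)c1OC
F2 | step 9 | methyl 4-methoxy-2,5-bis(methoxymethoxy)-3-(3-methylbut-2-enyl)benzoate | COCOc1cc(C(=O)OC)c(OCOC)c(CC=C(C)C)c1OC
F3 | step 9 | N,4-dimethoxy-2,5-bis(methoxymethoxy)-N-methyl-3-(3-methylbut-2-enyl)benzamide | COCOc1cc(C(=O)N(C)OC)c(OCOC)c(CC=C(C)C)c1OC
F4 | step 9 | (4-methylpent-3-enyl)magnesium bromide | CC(C)=CCC[Mg]Br
F5 | step 4 | methyl (2Z)-4-(methoxymethoxy)-2-(3-methylbut-2-enyl)-3-(trimethylsilyloxy)but-2-enoate | COCOC/C(O[Si](C)(C)C)=C(\CC=C(C)C)C(=O)OC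
F6 | step 4 | (1Z,3Z)-1-methoxy-4-(methoxymethoxy)-2-(3-methylbut-2-enyl)-1,3-bis(trimethylsilyloxy)buta-1,3-diene | COCO/C=C(O[Si](C)(C)C)/C(CC=C(C)C)=C(/OC)O[Si](C)(C)C
F7 | step 4 | 1-[2,4-dihydroxy-5-(methoxymethoxy)-3-(3-methylbut-2-enyl)phenyl]-5-methylhex-4-en-1-one | COCOc1cc(C(=O)CCC=C(C)C)c(O)c(CC=C(C)C)c1O
F8 | step 13 | 2-[4-methoxy-2,5-bis(methoxymethoxy)-3-(3-methylbut-2-enyl)phenyl]-3-(3-methylbut-2-enyl)-5,7-bis(prop-2-enyloxy)chromen-4-one | COCOc1cc(-c2oc3cc(OCC=C)cc(OCC=C)c3c(=O)c2CC=C(C)C)c(OCOC)c(CC=C(C)C)c1OC
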